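The runs were generated by integration with constants of no real substance; the scatter is artificial.

Follow the partner.

the same everywhere: substrate 0.050 M

| run | partner | capture agent | remark | time |
|---|---|---|---|---|
| Wednesday's | 0.0063 M | 0.015 M | run made earlier |  |
| Sunday's | 0.031 M | 0.015 M | run made earlier |  |
| east | 0.0350 M | 0.0150 M |  | 4.0 h |
| south | 0.0120 M | 0.0150 M |  | 6.0 h |

| run | time / h | target / % |
|---|---|---|
| Wednesday's | 0.250 | 0 |
| Wednesday's | 0.500 | 0.4 |
| Wednesday's | 1.33 | 3.5 |
| Wednesday's | 3.00 | 6.0 |
| Sunday's | 0.250 | 0.8 |
| Sunday's | 0.500 | 3.2 |
| Sunday's | 1.33 | 12.9 |
| Sunday's | 3.00 | 28.3 |

(readings scatter by 1 percentage point)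

- the winner by amount of target, in percent of the substrate charged; "neither" if no more than 2 percentage points parts them (east / south / neither)
- how much target is there at the end, in percent of the substrate charged: east
- how much target is there at the end, in percent of the substrate charged: south



I assumed that each target used one partner. South's partner charge over its substrate charge is 24.0 % and east's is 70.0 %. I called this ratio the partner ceiling: the most target, in percent of the substrate charged, at one partner per target. Partner is the limiting reagent against substrate in both flasks.

Dividing a reading by its run's ceiling gave the partner conversion, and the two earlier runs then drew nearly one curve, within their scatter. It started flat, with a mean of 4.17 % at 0.500 h. It then climbed to 24.3 % at 1.33 h and 46.6 % at 3.00 h.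

The slope read 0.242 h⁻¹ and then a lower 0.134 h⁻¹. But Wednesday's ceiling is 12.6 %, so a scatter of 1 percentage point weighed heavily in these means, the drop could be scatter, and I could not call it a knee. I still assumed a first-order lag running up to the ceiling, as a guess and not as a reading, and the last two means gave it a time constant of 4.78 h.

Carried forward, conversion reached 56.7 % at east's 4.0 h and 71.5 % at south's 6.0 h. My own reckoning was therefore 39.7 % for east and 17.2 % for south, so east led.

The forecast named east as the winner, with 40 % for east and 15 % for south, lower than mine on south. Its ground was that “partner limits the yield and some of it is lost to capture”.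

The flask gave 39.7 % in east and 20.8 % in south, so east won.

    substrate ⇌ open intermediate (K = 0.390, k = 0.00722 min⁻¹)
    partner → second intermediate (k = 0.0169 min⁻¹)
    open intermediate + second intermediate → target (k = 0.851 M⁻¹ min⁻¹)
    2 second intermediate → homo product (k = 0.0234 M⁻¹ min⁻¹)
    open intermediate + capture agent → trapped intermediate (k = 0.165 M⁻¹ min⁻¹)

South ended at 86.7 % of its ceiling, above the 71.5 % I had reckoned, while east ended at 56.7 % of its own. The shrinking supply of partner is the largest single effect on south's target, though not the whole of it: south with its partner held at the charged level holds 59.6 % target at 6.0 h, against 20.8 %. A neighbouring flask, south with 0.048 M of partner, has a ceiling of 96.0 % and ended at 58.7 % target, which is 61.2 % of that ceiling.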